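Rings: A = benzo ring, B = furan ring, C = pendant aryl ring. Last cuts: the ring C phenols come from benzyl ethers, and the C3 formyl group and the side-chain CH2OH both come from methyl esters.
Ring B is then cut at O1–C2. This turns the 2-arylbenzofuran-3-carboxylate into a 3-aroylbenzofuran-2(3H)-one, whose ring oxygen already sits on C7a and whose lactone carbonyl is the later formyl carbon.
Enabling feature: C2 of ring B is bonded only to O1, C3 and C1' of ring C, so it is a masked ketone carbon. Cutting C2–C1' and C2–C3 together releases it as CO and leaves a ring C bromide and a ring A benzofuran-2(3H)-one with an acidic C3–H.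
Forward order: the lactone ring is built on ring A (glyoxylate ortho-hydroxyalkylation of dihydroferulic acid, hydrogenolysis, lactonisation) and the ring C bromide is made (Dakin oxidation, benzylation). The three components are joined, acidic methanol exchanges the lactone ring for aromatic ring B, and ester reduction, MnO2 oxidation and debenzylation finish the route.
The side chain travels as a methyl ester: a free alcohol would open the aryl lactone and trap the aroylpalladium species, and a silyl ether would not outlast the acidic steps. The ester is reduced together with the C3 ester in one hydride step.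
Stereochemistry: the target has no stereocentre, and the racemic carbinol carbon made in step 1 is erased in step 2.

Key step: step 6

Assumption: the product of the key step is drawn as its 2-hydroxybenzofuran enol. It is one of several rapidly interconverting tautomers (keto lactone, exocyclic enol) that all enter the following step alike.

Step 1
Reactants: 1 dihydroferulic acid (3-(4-hydroxy-3-methoxyphenyl)propanoic acid); 2 glyoxylic acid (used as the monohydrate)
Product: 3 racemic 3-{3-[carboxy(hydroxy)methyl]-4-hydroxy-5-methoxyphenyl}propanoic acid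
Conditions: NaOH (3.5 equiv), H2O, N2, 25–40 °C; then aq. HCl to pH 1, EtOAc extraction
Reagents that add atoms: none
Why: Base-mediated ortho-hydroxyalkylation of a phenoxide with glyoxylate (the condensation run industrially on guaiacol) can only occur at the free ortho carbon because the side chain blocks the para position, and the new carbinol centre is racemic and disappears in step 2.

Step 2
Reactants: 3 racemic 3-{3-[carboxy(hydroxy)methyl]-4-hydroxy-5-methoxyphenyl}propanoic acid
Product: 5 methyl 3-[4-hydroxy-3-methoxy-5-(2-methoxy-2-oxoethyl)phenyl]propanoate, via the mandelate dimethyl ester 4 (not isolated)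
Conditions: H2SO4 (cat.), MeOH, reflux; then 10% Pd/C, H2 (4 bar), 50 °C, same pot
Reagents that add atoms: methanol, CO
Why: Fischer esterification followed by acid-promoted benzylic C–O hydrogenolysis over Pd/C is the standard mandelate-to-arylacetate reduction, helped here by the ortho-hydroxyl group that weakens the benzylic C–O bond, while arene, esters and methyl ether are inert.

Step 3
Reactants: 5 methyl 3-[4-hydroxy-3-methoxy-5-(2-methoxy-2-oxoethyl)phenyl]propanoate
Product: 6 methyl 3-(7-methoxy-2-oxo-2,3-dihydro-1-benzofuran-5-yl)propanoate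
Conditions: p-TsOH·H2O (10 mol%), toluene, reflux, MeOH distilled off
Reagents that add atoms: none
Why: Acid-catalysed lactonisation (intramolecular transesterification) of an ortho-hydroxyarylacetate closes the five-membered lactone once methanol is removed, and the remote aliphatic methyl ester has no hydroxyl partner and stays untouched.

Step 4
Reactants: 7 5-bromo-o-vanillin (5-bromo-2-hydroxy-3-methoxybenzaldehyde)
Product: 9 bromocatechol 5-bromo-3-methoxybenzene-1,2-diol, via the aryl formate 8 (not isolated)
Conditions: 30% aq. H2O2, NaOH, H2O–THF, N2, 0 °C to rt; then aq. HCl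
Reagents that add atoms: hydrogen peroxide, OO
Why: In the Dakin oxidation hydroperoxide adds to the ortho-hydroxybenzaldehyde, the electron-rich aryl group migrates to oxygen and the formate is saponified in situ, the aryl bromide being inert.

Step 5
Reactants: 9 bromocatechol 5-bromo-3-methoxybenzene-1,2-diol
Product: 10 aryl bromide 1,2-bis(benzyloxy)-5-bromo-3-methoxybenzene
Conditions: BnBr (2.3 equiv), K2CO3 (3 equiv), DMF, 60 °C
Reagents that add atoms: benzyl bromide, BrCc1ccccc1
Why: Double Williamson etherification of the catechol gives ethers that resist amine base, CO, methanolic HCl, hydride and MnO2 and can be removed at the end with BCl3.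

Step 6
Reactants: 6 methyl 3-(7-methoxy-2-oxo-2,3-dihydro-1-benzofuran-5-yl)propanoate; 10 aryl bromide 1,2-bis(benzyloxy)-5-bromo-3-methoxybenzene; 11 carbon monoxide
Product: 12 methyl 3-{3-[3,4-bis(benzyloxy)-5-methoxybenzoyl]-2-hydroxy-7-methoxy-1-benzofuran-5-yl}propanoate (enol form of the 3-aroylbenzofuran-2(3H)-one)
Conditions: Pd(OAc)2 (5 mol%), Xantphos (6 mol%), Et3N (3 equiv), CO (1 atm), degassed 1,4-dioxane, 80 °C; work-up with aq. citric acid
Reagents that add atoms: none
Why: Proposed new method: zerovalent palladium formed in situ inserts into the C–Br bond of 10, migratory insertion of CO gives the Xantphos-bound aroylpalladium bromide, and the triethylammonium enolate of 6 (a 2-oxidobenzofuran, aromatic and therefore within reach of a tertiary amine) displaces bromide and is acylated at C3 by reductive elimination, so that the C1'–CO and CO–C3 bonds arise in one operation. The closest known reaction type is the palladium-catalysed carbonylative α-arylation of ketones, malonates and 2-oxindoles with aryl bromides, the oxindole case running with the same mild amine base, whereas a lactone of the benzofuran-2(3H)-one class has not served as the carbon nucleophile. No ring closes and no stereocentre results, because C3 of 12 lies in a planar chelated enol. Carbonylation must outrun direct α-arylation, which the wide bite angle of Xantphos, the CO atmosphere, the electron-rich aryl group and the weakly nucleophilic amine-generated enolate all favour. C-acylation must win over O-acylation, and here any enol ester is itself an acyl donor that returns its aroyl group to the enolate pool, while deprotonation of the far more acidic 12 by a second equivalent of Et3N drains the equilibrium towards the C-acyl product. The methyl ester and the benzyl and methyl ethers are spectators, and strict exclusion of oxygen guards the enolate against oxidative dimerisation.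

Step 7
Reactants: 12 methyl 3-{3-[3,4-bis(benzyloxy)-5-methoxybenzoyl]-2-hydroxy-7-methoxy-1-benzofuran-5-yl}propanoate
Product: 14 methyl 2-[3,4-bis(benzyloxy)-5-methoxyphenyl]-7-methoxy-5-(3-methoxy-3-oxopropyl)-1-benzofuran-3-carboxylate, via the ring-opened keto ester 13 (not isolated)
Conditions: HCl (3 M in MeOH, anhydrous), reflux
Reagents that add atoms: methanol, CO
Why: Acid-catalysed methanolysis of the aryl lactone followed by cyclodehydration of the freed phenol onto the aryl ketone (the known 3-acylbenzofuranone to benzofuran-3-carboxylate rearrangement, a 5-exo-trig addition then loss of water) is driven by aromatisation of ring B, keeps the ring oxygen on C7a and turns the old lactone carbonyl into the C3 ester.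

Step 8
Reactants: 14 methyl 2-[3,4-bis(benzyloxy)-5-methoxyphenyl]-7-methoxy-5-(3-methoxy-3-oxopropyl)-1-benzofuran-3-carboxylate
Product: 15 diol 3-{2-[3,4-bis(benzyloxy)-5-methoxyphenyl]-3-(hydroxymethyl)-7-methoxy-1-benzofuran-5-yl}propan-1-ol
Conditions: i-Bu2AlH (6 equiv), CH2Cl2, −78 to 0 °C; aq. potassium sodium tartrate
Reagents that add atoms: none
Why: Exhaustive hydride reduction of both methyl esters with i-Bu2AlH delivers the side-chain alcohol and the C3 carbinol at once, the benzyl and methyl ethers and ring B being inert.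

Step 9
Reactants: 15 diol 3-{2-[3,4-bis(benzyloxy)-5-methoxyphenyl]-3-(hydroxymethyl)-7-methoxy-1-benzofuran-5-yl}propan-1-ol
Product: 16 aldehyde 2-[3,4-bis(benzyloxy)-5-methoxyphenyl]-5-(3-hydroxypropyl)-7-methoxy-1-benzofuran-3-carbaldehyde
Conditions: activated MnO2 (15 equiv), CH2Cl2, rt
Reagents that add atoms: none
Why: Chemoselective MnO2 oxidation touches only the benzofuran-3-ylmethanol, which is an activated benzylic-type alcohol, so the saturated primary alcohol of the side chain is left alone and oxidation stops at the aldehyde.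

Step 10
Reactants: 16 aldehyde 2-[3,4-bis(benzyloxy)-5-methoxyphenyl]-5-(3-hydroxypropyl)-7-methoxy-1-benzofuran-3-carbaldehyde
Product: 17 Mururin C (2-(3,4-dihydroxy-5-methoxyphenyl)-5-(3-hydroxypropyl)-7-methoxy-1-benzofuran-3-carbaldehyde)
Conditions: BCl3 (1 M in CH2Cl2, 6 equiv), pentamethylbenzene (6 equiv), CH2Cl2, −78 °C; then H2O
Reagents that add atoms: none
Why: Lewis-acid debenzylation with BCl3 and pentamethylbenzene as a non-basic benzyl cation scavenger cleaves aryl benzyl ethers at −78 °C without touching the aldehyde, the C2=C3 bond or the methyl ethers, all of which a late hydrogenolysis could endanger.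

Compound list
1 | dihydroferulic acid, 3-(4-hydroxy-3-methoxyphenyl)propanoic acid | COc1cc(CCC(=O)O)ccc1O | starting material
2 | glyoxylic acid | O=CC(=O)O | starting material
3 | 3-{3-[carboxy(hydroxy)methyl]-4-hydroxy-5-methoxyphenyl}propanoic acid (racemic) | COc1cc(CCC(=O)O)cc(C(O)C(=O)O)c1O | intermediate
4 | methyl 3-[4-hydroxy-3-(1-hydroxy-2-methoxy-2-oxoethyl)-5-methoxyphenyl]propanoate (racemic, formed in situ) | COC(=O)CCc1cc(OC)c(O)c(C(O)C(=O)OC)c1 | intermediate
5 | methyl 3-[4-hydroxy-3-methoxy-5-(2-methoxy-2-oxoethyl)phenyl]propanoate | COC(=O)CCc1cc(OC)c(O)c(CC(=O)OC)c1 | intermediate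
6 | methyl 3-(7-methoxy-2-oxo-2,3-dihydro-1-benzofuran-5-yl)propanoate | O=C1Cc2cc(CCC(=O)OC)cc(OC)c2O1 | intermediate
7 | 5-bromo-2-hydroxy-3-methoxybenzaldehyde | COc1cc(Br)cc(C=O)c1O | starting material
8 | 5-bromo-2-hydroxy-3-methoxyphenyl formate (formed in situ) | COc1cc(Br)cc(OC=O)c1O | intermediate
9 | 5-bromo-3-methoxybenzene-1,2-diol | COc1cc(Br)cc(O)c1O | intermediate
10 | 1,2-bis(benzyloxy)-5-bromo-3-methoxybenzene | COc1cc(Br)cc(OCc2ccccc2)c1OCc1ccccc1 | intermediate
11 | carbon monoxide | [C-]#[O+] | starting material
12 | methyl 3-{3-[3,4-bis(benzyloxy)-5-methoxybenzoyl]-2-hydroxy-7-methoxy-1-benzofuran-5-yl}propanoate | Oc1oc2c(OC)cc(CCC(=O)OC)cc2c1C(=O)c1cc(OC)c(OCc2ccccc2)c(OCc2ccccc2)c1 | intermediate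
13 | methyl 3-[3,4-bis(benzyloxy)-5-methoxyphenyl]-2-[2-hydroxy-3-methoxy-5-(3-methoxy-3-oxopropyl)phenyl]-3-oxopropanoate (racemic, formed in situ) | COC(=O)CCc1cc(OC)c(O)c(C(C(=O)OC)C(=O)c2cc(OC)c(OCc3ccccc3)c(OCc3ccccc3)c2)c1 | intermediate
14 | methyl 2-[3,4-bis(benzyloxy)-5-methoxyphenyl]-7-methoxy-5-(3-methoxy-3-oxopropyl)-1-benzofuran-3-carboxylate | COC(=O)CCc1cc(OC)c2oc(-c3cc(OC)c(OCc4ccccc4)c(OCc4ccccc4)c3)c(C(=O)OC)c2c1 | intermediate
15 | 3-{2-[3,4-bis(benzyloxy)-5-methoxyphenyl]-3-(hydroxymethyl)-7-methoxy-1-benzofuran-5-yl}propan-1-ol | OCCCc1cc(OC)c2oc(-c3cc(OC)c(OCc4ccccc4)c(OCc4ccccc4)c3)c(CO)c2c1 | intermediate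
16 | 2-[3,4-bis(benzyloxy)-5-methoxyphenyl]-5-(3-hydroxypropyl)-7-methoxy-1-benzofuran-3-carbaldehyde | OCCCc1cc(OC)c2oc(-c3cc(OC)c(OCc4ccccc4)c(OCc4ccccc4)c3)c(C=O)c2c1 | intermediate
17 | Mururin C | COc1cc(-c2oc3c(OC)cc(CCCO)cc3c2C=O)cc(O)c1O | target

Total step count: 10. Longest linear sequence: 8 steps (steps 1–3 and 6–10, from dihydroferulic acid).

Steps most likely to fail

Step 6. Oxidative addition of the electron-rich bromide may be slow under CO. The lactone enolate may be lost to self-condensation or oxidative coupling at 80 °C, and direct arylation or persistent O-acylation may compete.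

The fallback separates the delivery of the one-carbon unit from the C–C bond formation and uses only classical chemistry. It sets out from 10, uses 6 as the partner, and returns at 12.
- Bromine–lithium exchange (n-BuLi, THF, −78 °C) gives [3,4-bis(benzyloxy)-5-methoxyphenyl]lithium F1.
- CO2 followed by aq. HCl converts this into 3,4-bis(benzyloxy)-5-methoxybenzoic acid F2.
- Oxalyl chloride with catalytic DMF in CH2Cl2 gives 3,4-bis(benzyloxy)-5-methoxybenzoyl chloride F3.
- Treatment of 6 with Et3N and F3 in CH2Cl2 at 0 °C gives the enol ester methyl 3-{2-[3,4-bis(benzyloxy)-5-methoxybenzoyloxy]-7-methoxy-1-benzofuran-5-yl}propanoate F4.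
- Catalytic DMAP moves the aroyl group from oxygen to C3 (Steglich-type O-to-C acyl shift, the established way to 3-acylbenzofuranones) to give 12.

Step 1. Attack through the hindered ortho carbon may be slow enough for Cannizzaro disproportionation of glyoxylate to consume the electrophile, and the very polar product may be hard to extract from water.

The fallback installs the two-carbon arm by a sigmatropic route instead. It sets out from 1, bypasses steps 1–3, and returns at 6.
- Fischer esterification (MeOH, cat. H2SO4, reflux) gives methyl 3-(4-hydroxy-3-methoxyphenyl)propanoate F5.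
- Allyl bromide and K2CO3 in acetone give methyl 3-[3-methoxy-4-(prop-2-en-1-yloxy)phenyl]propanoate F6.
- Aromatic Claisen rearrangement (N,N-diethylaniline, 200 °C) can only deliver the allyl group to the single free ortho carbon, giving methyl 3-[4-hydroxy-3-methoxy-5-(prop-2-en-1-yl)phenyl]propanoate F7.
- Ozonolysis (O3, CH2Cl2–MeOH, −78 °C, then Me2S) gives, after spontaneous ring closure, the racemic lactol methyl 3-(2-hydroxy-7-methoxy-2,3-dihydro-1-benzofuran-5-yl)propanoate F8.
- Dess–Martin periodinane buffered with NaHCO3 in CH2Cl2 oxidises the lactol to 6.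

Step 10. The boron Lewis acid may also strip the methyl ether next to the freed catechol by chelation, convert the side-chain alcohol into a chloride, or allow benzylation of the electron-rich rings. The catechol aldehyde may also suffer on work-up.

The fallback removes the benzyl groups earlier by a different mechanism and replaces them with fluoride-labile groups. It sets out from 14 and returns at 17.
- Hydrogenolysis (H2, 10% Pd/C, EtOAc–MeOH, rt) gives methyl 2-(3,4-dihydroxy-5-methoxyphenyl)-7-methoxy-5-(3-methoxy-3-oxopropyl)-1-benzofuran-3-carboxylate F9.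
- TBSCl and imidazole in DMF give the bis(silyl ether) methyl 2-{3,4-bis[(tert-butyldimethylsilyl)oxy]-5-methoxyphenyl}-7-methoxy-5-(3-methoxy-3-oxopropyl)-1-benzofuran-3-carboxylate F10.
- i-Bu2AlH gives the diol 3-{2-{3,4-bis[(tert-butyldimethylsilyl)oxy]-5-methoxyphenyl}-3-(hydroxymethyl)-7-methoxy-1-benzofuran-5-yl}propan-1-ol F11.
- MnO2 gives the aldehyde 2-{3,4-bis[(tert-butyldimethylsilyl)oxy]-5-methoxyphenyl}-5-(3-hydroxypropyl)-7-methoxy-1-benzofuran-3-carbaldehyde F12.
- Et3N·3HF in THF at 0 °C releases 17.

Further compounds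
F1 | step 6 | [3,4-bis(benzyloxy)-5-methoxyphenyl]lithium | [Li]c1cc(OC)c(OCc2ccccc2)c(OCc2ccccc2)c1
F2 | step 6 | 3,4-bis(benzyloxy)-5-methoxybenzoic acid | COc1cc(C(=O)O)cc(OCc2ccccc2)c1OCc1ccccc1
F3 | step 6 | 3,4-bis(benzyloxy)-5-methoxybenzoyl chloride | COc1cc(C(=O)Cl)cc(OCc2ccccc2)c1OCc1ccccc1
F4 | step 6 | methyl 3-{2-[3,4-bis(benzyloxy)-5-methoxybenzoyloxy]-7-methoxy-1-benzofuran-5-yl}propanoate | COC(=O)CCc1cc(OC)c2oc(OC(=O)c3cc(OC)c(OCc4ccccc4)c(OCc4ccccc4)c3)cc2c1
F5 | step 1 | methyl 3-(4-hydroxy-3-methoxyphenyl)propanoate | COC(=O)CCc1ccc(O)c(OC)c1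
F6 | step 1 | methyl 3-[3-methoxy-4-(prop-2-en-1-yloxy)phenyl]propanoate | C=CCOc1ccc(CCC(=O)OC)cc1OC
F7 | step 1 | methyl 3-[4-hydroxy-3-methoxy-5-(prop-2-en-1-yl)phenyl]propanoate | C=CCc1cc(CCC(=O)OC)cc(OC)c1O
F8 | step 1 | methyl 3-(2-hydroxy-7-methoxy-2,3-dihydro-1-benzofuran-5-yl)propanoate (racemic) | COC(=O)CCc1cc(OC)c2OC(O)Cc2c1
F9 | step 10 | methyl 2-(3,4-dihydroxy-5-methoxyphenyl)-7-methoxy-5-(3-methoxy-3-oxopropyl)-1-benzofuran-3-carboxylate | COC(=O)CCc1cc(OC)c2oc(-c3cc(O)c(O)c(OC)c3)c(C(=O)OC)c2c1
F10 | step 10 | methyl 2-{3,4-bis[(tert-butyldimethylsilyl)oxy]-5-methoxyphenyl}-7-methoxy-5-(3-methoxy-3-oxopropyl)-1-benzofuran-3-carboxylate | COC(=O)CCc1cc(OC)c2oc(-c3cc(OC)c(O[Si](C)(C)C(C)(C)C)c(O[Si](C)(C)C(C)(C)C)c3)c(C(=O)OC)c2c1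
F11 | step 10 | 3-{2-{3,4-bis[(tert-butyldimethylsilyl)oxy]-5-methoxyphenyl}-3-(hydroxymethyl)-7-methoxy-1-benzofuran-5-yl}propan-1-ol | OCCCc1cc(OC)c2oc(-c3cc(OC)c(O[Si](C)(C)C(C)(C)C)c(O[Si](C)(C)C(C)(C)C)c3)c(CO)c2c1
F12 | step 10 | 2-{3,4-bis[(tert-butyldimethylsilyl)oxy]-5-methoxyphenyl}-5-(3-hydroxypropyl)-7-methoxy-1-benzofuran-3-carbaldehyde | OCCCc1cc(OC)c2oc(-c3cc(OC)c(O[Si](C)(C)C(C)(C)C)c(O[Si](C)(C)C(C)(C)C)c3)c(C=O)c2c1
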